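The ratio I started from was Jc to the whole racemate, not Jc to Ja.

| setting | oak | ash | dusk | dawn |
|---|---|---|---|---|
| Ja | 0.50 M | 0.50 M | 1.0 M | 1.0 M |
| Jb | 0.50 M | 0.50 M | 1.0 M | 1.0 M |
| Jc | 0.80 equiv | 0.80 equiv | 0.800 equiv | 0.800 equiv |
| temperature | 115 °C | 126 °C | 130 °C | 110 °C |
| remark | run made earlier | run made earlier |  |  |
| time |  |  | 8.0 min | 8.0 min |

- oak (time / min: Je / %): 0.833: 0; 3.00: 11; 5.00: 10; 6.00: 16; 10.0: 16; 12.0: 13; 15.0: 13
- ash (time / min: Je / %): 0.417: 5; 1.33: 9; 2.50: 10; 3.00: 10; 5.00: 15; 6.00: 15; 8.00: 15

(each reading ± 1.5 percentage points)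

- Jc is single-handed; Ja and Jb are mirror images of each other, charged as a racemate, each of them at the stated concentration
- the handed part of Jc does not stay in what it makes, so the products of the two hands are mirror images too

- the flask that comes out highest in amount of Je, in percent of the Ja and Jb together charged, or "all alike" when all lie within 1.5 percentage points (dusk / dawn / all alike)
- Je at the end, in percent of the Ja and Jb together charged, dusk
- Je at the end, in percent of the Ja and Jb together charged, dawn

Ja and Jb stand at equal strength, so the Jc fraction of the charge is: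

Jc fraction = 0.800 equiv / 2 = 40.0%

If Jc is the limiting reagent and each product takes one Jc, products stop at that fraction, and the Je plateau shows what share of it ends as Je. From the last three ash readings:

return = 15.0% / 40.0% = 0.375

I called this the return on Jc: the Je formed per unit of Jc charged, both counted as fractions of the charge.

To test whether one number was enough, I took the last four oak readings, which average 14.5%. That is 0.5 percentage points from ash, under the scatter of 1.5 points. But both runs stood at 0.50 M, so they tested temperature, not concentration. Dusk and dawn share the same Jc fraction, so I reckoned: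

Je = 0.375 × 40.0% = 15.0%

The oak readings, with their scatter of 1.5 points, gave no firm time of levelling, so my reckoning left open whether dawn at 110 °C would reach its plateau within 8.0 min.

The forecast said all alike, with 15% for dusk and 14.5% for dawn, calling the plateau “a limit rather than a rate effect”. Its dawn figure lies 0.5 points below mine.

The flasks came out all alike, with dusk at 15.5% and dawn at 15.9%.

    Jc + Ja → Je (k = 0.00305 M⁻¹ s⁻¹, Ea = 80.0 kJ mol⁻¹)
    Jc + Jb → Jf (k = 0.00173 M⁻¹ s⁻¹, Ea = 97.0 kJ mol⁻¹)
    Je ⇌ Jf (k = 3.45 × 10⁻⁴ s⁻¹, Ea = 121 kJ mol⁻¹)
    2 Jc → Jd (k = 0.00172 M⁻¹ s⁻¹, Ea = 89.0 kJ mol⁻¹)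
    (constants at 110 °C)

The return was 0.387 in dusk and 0.397 in dawn. The neighbour of dusk with 0.320 equiv of Jc has a Jc fraction of 16.0%, so the return foretold 6.00%; it gave 7.28%, a return of 0.455. At ten times the time, Je stood at 15.3% in dusk and 15.5% in dawn. Dusk had 0.094% of its Jc left at 8.00 min, but dawn still held 10%, and its Jf rose from 10.9% at 8.00 min to 15.2% at 80.0 min.

(Readings and results come from a simulation from invented constants.)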